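**Plan**

- Retrosynthesis: the two aryl O–Si bonds and the N-acyl bond of the saturated arm are cut first; the C1' arm is then taken back from CH2NH2 through CH2N3 and CH2OH to a methyl ester.
- Ring B (the ring with the saturated arm) is then opened across C3'–C4' and C5'–C6'. It carries OH on C4' flanked by OMe on C3' and by the ring-A aryl on C5', with the arm carbon para on C1'. That is the pattern an aryl silyl ynol ether (C4'≡C5') leaves on C3 and C6 of a 3-methoxy-2-pyrone-5-carboxylate once CO2 is lost.
- Forward: ring A is bought as capsaicin; C5 is formylated, the phenol silylated, the aldehyde homologated to the alkyne, and the acetylide oxidised and O-silylated. The pyrone is built from dimethyl 2-oxoglutarate by ketalisation, enol-ether formation and aminomethylenation/lactonisation.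
- Ring B, and with it the biaryl bond, arises in the cycloaddition/decarboxylation. The ester is then reduced, converted to the amine through the azide, acylated with 8-methylnonanoic acid, and both silyl ethers are removed with fluoride.
- The target has no stereocentre. Its one stereo-element, the E-alkene, comes in with capsaicin and meets no hydrogenation, halogen electrophile or strong acid in the main line (the azide is reduced with a phosphine for that reason).

Key step: step 8

Remark: capsaicin numbering is used (C1 carries the CH2N arm, C3 OMe, C4 OH, C5 the free position ortho to OH; primes mark ring B). Commercial capsaicin is taken as the pure E isomer, and the di-ortho-substituted biaryl axis is assumed to rotate freely at room temperature, so no axial stereochemistry is addressed.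

**Route**

Step 1
Reactants: 1 capsaicin
Product: 3 5-formylcapsaicin, via hydroxymethyl phenol 2 (not isolated)
Conditions: MgCl2, Et3N, (CH2O)n, MeCN, 80 °C; aq. HCl work-up
Reagents that add atoms: paraformaldehyde (as formaldehyde), C=O
Why: Casnati–Skattebøl ortho-formylation, in which the magnesium phenoxide directs formaldehyde to the only free ortho position (C5, the other being blocked by OMe) and the benzylic alkoxide of 2 is oxidised in the flask by hydride transfer to a second formaldehyde, under conditions that leave the amide and the isolated E-alkene alone.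

Step 2
Reactants: 3 5-formylcapsaicin
Product: 4 O-triisopropylsilyl-5-formylcapsaicin
Conditions: iPr3SiCl, imidazole, DMAP (cat.), DMF, 40 °C
Reagents that add atoms: chlorotriisopropylsilane, CC(C)[Si](Cl)(C(C)C)C(C)C
Why: Standard silylation of a phenol, with the bulky triisopropylsilyl group chosen because it should withstand organolithium bases, hydride and the thermal key step and still fall to fluoride at the end.

Step 3
Reactants: 4 O-triisopropylsilyl-5-formylcapsaicin
Product: 5 O-triisopropylsilyl-5-ethynylcapsaicin
Conditions: Me3SiCHN2 (2.5 equiv), n-BuLi (2.4 equiv), THF, −78 °C; then 4, −78 °C → rt; aq. NH4Cl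
Reagents that add atoms: (trimethylsilyl)diazomethane, C[Si](C)(C)C=[N+]=[N-]
Why: Colvin rearrangement, in which lithiated (trimethylsilyl)diazomethane adds to the aryl aldehyde, Peterson elimination and loss of N2 give an alkylidene carbene, and its 1,2-hydrogen shift delivers the terminal alkyne; the excess reagent parks the amide as its inert lithium salt and no methanolic base is present to endanger the aryl silyl ether.

Step 4
Reactants: 5 O-triisopropylsilyl-5-ethynylcapsaicin
Product: 8 O-triisopropylsilyl-5-[(triisopropylsilyloxy)ethynyl]capsaicin, via dilithium acetylide 6 (not isolated), via lithium ynolate 7 (not isolated)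
Conditions: n-BuLi (2.1 equiv), THF, −78 °C; LiOOtBu (from tBuOOH and LiN(SiMe3)2), −78 → 0 °C; iPr3SiOTf, −78 °C → rt; aq. NaHCO3
Reagents that add atoms: tert-butyl hydroperoxide, CC(C)(C)OO; triisopropylsilyl triflate, CC(C)[Si](OS(=O)(=O)C(F)(F)F)(C(C)C)C(C)C
Why: Electrophilic oxygen transfer from lithium tert-butyl peroxide to a lithium acetylide gives the ynolate, which a hindered silyl triflate traps on oxygen (the established route to triisopropylsilyl ynol ethers of aryl alkynes); the amide rides along as its lithium salt and any O-silyl imidate should revert on bicarbonate work-up.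

Step 5
Reactants: 9 dimethyl 2-oxoglutarate
Product: 10 dimethyl 2,2-dimethoxypentanedioate
Conditions: HC(OMe)3, MeOH, H2SO4 (cat.), 60 °C
Reagents that add atoms: trimethyl orthoformate, COC(OC)OC; methanol, CO
Why: Acid-catalysed ketalisation of an α-keto ester with the orthoformate as water scavenger, which masks the ketone so that C3 is no longer the acidic site of the chain.

Step 6
Reactants: 10 dimethyl 2,2-dimethoxypentanedioate
Product: 11 dimethyl 2-methoxypent-2-enedioate
Conditions: TsOH·H2O (cat.), neat, 150 °C, MeOH distilled off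
Reagents that add atoms: none
Why: Acid-catalysed thermal loss of methanol from a ketal (the classical entry to 2-alkoxyacrylates) can place the enol-ether double bond only between C2 and C3, which turns the C4 methylene into a vinylogous, glutaconate-type acidic position; either alkene geometry serves.

Step 7
Reactants: 11 dimethyl 2-methoxypent-2-enedioate
Product: 13 methyl 3-methoxy-2-oxo-2H-pyran-5-carboxylate, via dienamine diester 12 (not isolated)
Conditions: Me2NCH(OMe)2, PhMe, 100 °C; evaporate; TsOH·H2O (1.1 equiv), PhMe, 80 °C
Reagents that add atoms: N,N-dimethylformamide dimethyl acetal, COC(OC)N(C)C; water, O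
Why: Aminomethylenation of the activated C4 methylene by an amide acetal, hydrolysis of the enamine to the hydroxymethylene compound and lactonisation onto the C1 ester is the formylglutaconate-to-coumalate ring closure, and the push–pull diene should isomerise freely under acid so that the geometry needed for closure is reached.

Step 8
Reactants: 8 O-triisopropylsilyl-5-[(triisopropylsilyloxy)ethynyl]capsaicin; 13 methyl 3-methoxy-2-oxo-2H-pyran-5-carboxylate (1.5 equiv)
Product: 15 methyl 3-methoxy-4-(triisopropylsilyloxy)-5-(O-triisopropylsilylcapsaicin-5-yl)benzoate, via bridged bicyclic lactone 14 (not isolated)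
Conditions: PhMe (degassed), 100 °C, sealed tube
Reagents that add atoms: none
Why: Proposed new method: the silyl ynol ether is a ketene-acetal-like π-nucleophile whose aryl-bearing carbon should attack C6 of the pyrone (the electrophilic terminus next to the ring oxygen and vinylogous to the C5 ester), after which the silyloxy-bearing carbon closes onto C3 in an asynchronous inverse-demand (4+2) cycloaddition to give the 2-oxabicyclo[2.2.2]octadienone 14. Retro-(4+2) loss of CO2 from 14 is expected to be fast and irreversible at this temperature, so ring B is closed by intermolecular annulation (new bonds C3'–C4' and C5'–C6') and aromatised by cycloreversion, with OMe, OSi, aryl and ester already on C3', C4', C5' and C1'. The closest known reaction type is the Diels–Alder/decarboxylation of 2-pyrone-5-carboxylates with ynamines, alkoxyalkynes and ketene acetals, together with thermal benzannulations of triisopropylsilyl ynol ethers, which show that such ynol ethers tolerate hot toluene. No stereocentre remains in the product (the two bridgeheads of racemic 14 are destroyed on aromatisation) and the E-alkene is a spectator. The step needs regioselectivity, secured by the polarity match described above, which is the orientation that puts silyloxy beside methoxy and the aryl group meta to the ester; it also needs chemoselectivity for the electron-rich alkyne over the unactivated chain alkene, secured by the large difference in nucleophilicity under reagent-free conditions.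

Step 9
Reactants: 15 methyl 3-methoxy-4-(triisopropylsilyloxy)-5-(O-triisopropylsilylcapsaicin-5-yl)benzoate
Product: 16 5-[5-(hydroxymethyl)-3-methoxy-2-(triisopropylsilyloxy)phenyl]-O-triisopropylsilylcapsaicin
Conditions: LiBH4, THF, MeOH (1 equiv), 0 → 40 °C
Reagents that add atoms: none
Why: Chemoselective ester reduction with lithium borohydride, a reagent that leaves secondary amides, aryl silyl ethers and isolated alkenes untouched.

Step 10
Reactants: 16 5-[5-(hydroxymethyl)-3-methoxy-2-(triisopropylsilyloxy)phenyl]-O-triisopropylsilylcapsaicin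
Product: 18 5-[5-(azidomethyl)-3-methoxy-2-(triisopropylsilyloxy)phenyl]-O-triisopropylsilylcapsaicin, via benzylic diphenyl phosphate 17 (not isolated)
Conditions: (PhO)2P(O)N3, DBU, PhMe, 0 °C → rt
Reagents that add atoms: diphenylphosphoryl azide, O=P(N=[N+]=[N-])(Oc1ccccc1)Oc1ccccc1
Why: Phosphorylation of the benzylic alcohol followed by displacement with the azide released in the flask is a standard one-flask azidation that is especially easy at an electron-rich benzylic carbon, and the amidine base is too mild to cleave the aryl silyl ethers.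

Step 11
Reactants: 18 5-[5-(azidomethyl)-3-methoxy-2-(triisopropylsilyloxy)phenyl]-O-triisopropylsilylcapsaicin
Product: 20 5-[5-(aminomethyl)-3-methoxy-2-(triisopropylsilyloxy)phenyl]-O-triisopropylsilylcapsaicin, via iminophosphorane 19 (not isolated)
Conditions: PPh3, THF, rt; then H2O, 50 °C
Reagents that add atoms: none
Why: Staudinger reduction of the azide through the iminophosphorane, chosen over hydrogenation because it cannot touch the E-alkene of the capsaicin chain.

Step 12
Reactants: 20 5-[5-(aminomethyl)-3-methoxy-2-(triisopropylsilyloxy)phenyl]-O-triisopropylsilylcapsaicin; 21 8-methylnonanoic acid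
Product: 23 O,O'-bis(triisopropylsilyl)-6'',7''-dihydro-5',5'''-dicapsaicin, via benzotriazolyl ester 22 (not isolated)
Conditions: EDC·HCl, HOBt, CH2Cl2, 0 °C → rt
Reagents that add atoms: none
Why: Carbodiimide amide coupling through the benzotriazolyl active ester, in which the primary benzylic amine is the only nucleophile left in the molecule.

Step 13
Reactants: 23 O,O'-bis(triisopropylsilyl)-6'',7''-dihydro-5',5'''-dicapsaicin
Product: 24 6'',7''-dihydro-5',5'''-dicapsaicin
Conditions: Bu4NF, AcOH, THF, 0 °C → rt
Reagents that add atoms: none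
Why: Fluoride cleavage of both aryl silyl ethers, buffered with acetic acid so that the electron-rich biphenol is not exposed to air as its phenoxide, under conditions to which the amides and the alkene are inert.

**Compound list**

1 | capsaicin, (E)-N-(4-hydroxy-3-methoxybenzyl)-8-methylnon-6-enamide | COc1cc(CNC(=O)CCCC/C=C/C(C)C)ccc1O | starting material
2 | 5-(hydroxymethyl)capsaicin (present as its magnesium salt) | COc1cc(CNC(=O)CCCC/C=C/C(C)C)cc(CO)c1O | intermediate (not isolated)
3 | 5-formylcapsaicin, (E)-N-(3-formyl-4-hydroxy-5-methoxybenzyl)-8-methylnon-6-enamide | COc1cc(CNC(=O)CCCC/C=C/C(C)C)cc(C=O)c1O | intermediate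
4 | O-triisopropylsilyl-5-formylcapsaicin | COc1cc(CNC(=O)CCCC/C=C/C(C)C)cc(C=O)c1O[Si](C(C)C)(C(C)C)C(C)C | intermediate
5 | O-triisopropylsilyl-5-ethynylcapsaicin | COc1cc(CNC(=O)CCCC/C=C/C(C)C)cc(C#C)c1O[Si](C(C)C)(C(C)C)C(C)C | intermediate
6 | dilithium salt of 5 (amidate and acetylide) | [Li+].[Li+].COc1cc(C[N-]C(=O)CCCC/C=C/C(C)C)cc(C#[C-])c1O[Si](C(C)C)(C(C)C)C(C)C | intermediate (not isolated)
7 | dilithium amidate ynolate of O-triisopropylsilyl-5-(hydroxyethynyl)capsaicin | [Li+].[Li+].COc1cc(C[N-]C(=O)CCCC/C=C/C(C)C)cc(C#C[O-])c1O[Si](C(C)C)(C(C)C)C(C)C | intermediate (not isolated)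
8 | O-triisopropylsilyl-5-[(triisopropylsilyloxy)ethynyl]capsaicin | COc1cc(CNC(=O)CCCC/C=C/C(C)C)cc(C#CO[Si](C(C)C)(C(C)C)C(C)C)c1O[Si](C(C)C)(C(C)C)C(C)C | intermediate
9 | dimethyl 2-oxoglutarate (dimethyl 2-oxopentanedioate) | COC(=O)CCC(=O)C(=O)OC | starting material
10 | dimethyl 2,2-dimethoxypentanedioate | COC(=O)CCC(OC)(OC)C(=O)OC | intermediate
11 | dimethyl 2-methoxypent-2-enedioate (mixture of alkene isomers, both serve) | COC(=O)CC=C(OC)C(=O)OC | intermediate
12 | dimethyl 4-[(dimethylamino)methylidene]-2-methoxypent-2-enedioate (mixture of alkene isomers) | COC(=O)C(=CN(C)C)C=C(OC)C(=O)OC | intermediate (not isolated)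
13 | methyl 3-methoxy-2-oxo-2H-pyran-5-carboxylate | COC(=O)C1=COC(=O)C(OC)=C1 | intermediate
14 | methyl 4-methoxy-3-oxo-8-(triisopropylsilyloxy)-7-(O-triisopropylsilylcapsaicin-5-yl)-2-oxabicyclo[2.2.2]octa-5,7-diene-6-carboxylate (racemic; bridgeheads fixed by the bicycle) | COC(=O)C1=CC2(OC)C(=O)OC1C(c1cc(CNC(=O)CCCC/C=C/C(C)C)cc(OC)c1O[Si](C(C)C)(C(C)C)C(C)C)=C2O[Si](C(C)C)(C(C)C)C(C)C | intermediate (not isolated)
15 | methyl 3-methoxy-4-(triisopropylsilyloxy)-5-(O-triisopropylsilylcapsaicin-5-yl)benzoate | COC(=O)c1cc(OC)c(O[Si](C(C)C)(C(C)C)C(C)C)c(-c2cc(CNC(=O)CCCC/C=C/C(C)C)cc(OC)c2O[Si](C(C)C)(C(C)C)C(C)C)c1 | intermediate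
16 | 5-[5-(hydroxymethyl)-3-methoxy-2-(triisopropylsilyloxy)phenyl]-O-triisopropylsilylcapsaicin | OCc1cc(OC)c(O[Si](C(C)C)(C(C)C)C(C)C)c(-c2cc(CNC(=O)CCCC/C=C/C(C)C)cc(OC)c2O[Si](C(C)C)(C(C)C)C(C)C)c1 | intermediate
17 | benzylic diphenyl phosphate of 16 | O=P(OCc1cc(OC)c(O[Si](C(C)C)(C(C)C)C(C)C)c(-c2cc(CNC(=O)CCCC/C=C/C(C)C)cc(OC)c2O[Si](C(C)C)(C(C)C)C(C)C)c1)(Oc1ccccc1)Oc1ccccc1 | intermediate (not isolated)
18 | 5-[5-(azidomethyl)-3-methoxy-2-(triisopropylsilyloxy)phenyl]-O-triisopropylsilylcapsaicin | [N-]=[N+]=NCc1cc(OC)c(O[Si](C(C)C)(C(C)C)C(C)C)c(-c2cc(CNC(=O)CCCC/C=C/C(C)C)cc(OC)c2O[Si](C(C)C)(C(C)C)C(C)C)c1 | intermediate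
19 | N-benzyl triphenyliminophosphorane derived from 18 | c1ccc(cc1)P(=NCc1cc(OC)c(O[Si](C(C)C)(C(C)C)C(C)C)c(-c2cc(CNC(=O)CCCC/C=C/C(C)C)cc(OC)c2O[Si](C(C)C)(C(C)C)C(C)C)c1)(c1ccccc1)c1ccccc1 | intermediate (not isolated)
20 | 5-[5-(aminomethyl)-3-methoxy-2-(triisopropylsilyloxy)phenyl]-O-triisopropylsilylcapsaicin | NCc1cc(OC)c(O[Si](C(C)C)(C(C)C)C(C)C)c(-c2cc(CNC(=O)CCCC/C=C/C(C)C)cc(OC)c2O[Si](C(C)C)(C(C)C)C(C)C)c1 | intermediate
21 | 8-methylnonanoic acid | CC(C)CCCCCCC(=O)O | starting material
22 | 1H-benzotriazol-1-yl 8-methylnonanoate | CC(C)CCCCCCC(=O)On1nnc2ccccc12 | intermediate (not isolated)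
23 | O,O'-bis(triisopropylsilyl)-6'',7''-dihydro-5',5'''-dicapsaicin | CC(C)CCCCCCC(=O)NCc1cc(OC)c(O[Si](C(C)C)(C(C)C)C(C)C)c(-c2cc(CNC(=O)CCCC/C=C/C(C)C)cc(OC)c2O[Si](C(C)C)(C(C)C)C(C)C)c1 | intermediate
24 | 6'',7''-dihydro-5',5'''-dicapsaicin | COc1cc(CNC(=O)CCCC/C=C/C(C)C)cc(-c2cc(CNC(=O)CCCCCCC(C)C)cc(OC)c2O)c1O | target

**Step count**

Total: 13 steps. Longest linear sequence: 10 steps (steps 1–4 and 8–13, from capsaicin); the pyrone branch (steps 5–7) joins at step 8.

**Steps most likely to fail**

1. Step 8 (proposed new method). The 3-methoxy group makes the pyrone a weaker electron-poor diene, so the cycloaddition may be slower than the thermal 1,3-silyl shift of the ynol ether to a silylketene. The stepwise addition may also stall after the first C–C bond, or regiocontrol may erode. The fallback makes the biaryl bond by cross-coupling, using known chemistry only; it sets out from capsaicin 1 and rejoins the route at 15. Capsaicin 1 would be iodinated at C5 (I2, NaHCO3, THF–H2O, 0 °C, where phenoxide iodination should outrun addition to the isolated alkene) to give 5-iodocapsaicin F1, and silylated (iPr3SiCl, imidazole, DMF) to O-triisopropylsilyl-5-iodocapsaicin F2. Commercial methyl 5-iodovanillate would be silylated in the same way to methyl 3-iodo-5-methoxy-4-(triisopropylsilyloxy)benzoate F3 and converted by Miyaura borylation (bis(pinacolato)diboron, PdCl2(dppf), KOAc, dioxane, 90 °C) into methyl 3-methoxy-5-(4,4,5,5-tetramethyl-1,3,2-dioxaborolan-2-yl)-4-(triisopropylsilyloxy)benzoate F4. Suzuki–Miyaura coupling of F2 with F4 (Pd(OAc)2, SPhos, K3PO4, PhMe–H2O, 80 °C) should give 15, from which steps 9–13 follow unchanged.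

2. Step 7. The acid-mediated ring closure may hydrolyse the 2-methoxy enol ether (leading to the 3-hydroxypyrone), or the C2=C3 bond may not reach the geometry needed for lactonisation; the aminomethylenation may also stop short. The fallback closes the ring before the unsaturation is introduced, so no alkene geometry is involved; it sets out from ketal 10 and returns at 13, replacing steps 6 and 7. Claisen formylation of 10 (NaH, HCO2Me, THF, 0 °C → rt) can occur only at C4, the sole enolisable position next to an ester, and should give dimethyl 4-formyl-2,2-dimethoxypentanedioate F5 (as its hydroxymethylene tautomer). Heating with TsOH in toluene with removal of methanol should lactonise it to methyl 3,3-dimethoxy-2-oxo-3,4-dihydro-2H-pyran-5-carboxylate F6, which loses methanol from the ketal under the same conditions to give 13.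

3. Step 4. Oxygen transfer to the hindered ortho-silyloxy aryl acetylide may be incomplete, and the lithium amidate may interfere through aggregation or by consuming the silylating agent, so that recovered alkyne or C-silylated ketene results. The fallback generates the same ynolate by ester homologation instead of acetylide oxidation; it sets out from aldehyde 4 and returns at ynolate 7, hence at 8. Pinnick oxidation of 4 (NaClO2, NaH2PO4, 2-methyl-2-butene, tBuOH–H2O) should give O-triisopropylsilylcapsaicin-5-carboxylic acid F7, and esterification (Me3SiCHN2, MeOH–PhMe) methyl O-triisopropylsilylcapsaicin-5-carboxylate F8. Kowalski ester homologation follows: LiCHBr2 (from CH2Br2 and lithium 2,2,6,6-tetramethylpiperidide, THF, −78 °C, with one extra equivalent of base for the amide) should give O-triisopropylsilyl-5-(dibromoacetyl)capsaicin F9 as its lithium enolate. n-BuLi (−78 °C → rt) then triggers bromine–lithium exchange and 1,2-aryl shift to ynolate 7, which is trapped with iPr3SiOTf as in step 4 to give 8.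

**Further compounds**

F1 | step 8 | 5-iodocapsaicin | COc1cc(CNC(=O)CCCC/C=C/C(C)C)cc(I)c1O
F2 | step 8 | O-triisopropylsilyl-5-iodocapsaicin | COc1cc(CNC(=O)CCCC/C=C/C(C)C)cc(I)c1O[Si](C(C)C)(C(C)C)C(C)C
F3 | step 8 | methyl 3-iodo-5-methoxy-4-(triisopropylsilyloxy)benzoate | COC(=O)c1cc(I)c(O[Si](C(C)C)(C(C)C)C(C)C)c(OC)c1
F4 | step 8 | methyl 3-methoxy-5-(4,4,5,5-tetramethyl-1,3,2-dioxaborolan-2-yl)-4-(triisopropylsilyloxy)benzoate | COC(=O)c1cc(B2OC(C)(C)C(C)(C)O2)c(O[Si](C(C)C)(C(C)C)C(C)C)c(OC)c1
F5 | step 7 | dimethyl 4-formyl-2,2-dimethoxypentanedioate | COC(=O)C(C=O)CC(OC)(OC)C(=O)OC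
F6 | step 7 | methyl 3,3-dimethoxy-2-oxo-3,4-dihydro-2H-pyran-5-carboxylate | COC(=O)C1=COC(=O)C(OC)(OC)C1
F7 | step 4 | O-triisopropylsilylcapsaicin-5-carboxylic acid | COc1cc(CNC(=O)CCCC/C=C/C(C)C)cc(C(=O)O)c1O[Si](C(C)C)(C(C)C)C(C)C
F8 | step 4 | methyl O-triisopropylsilylcapsaicin-5-carboxylate | COC(=O)c1cc(CNC(=O)CCCC/C=C/C(C)C)cc(OC)c1O[Si](C(C)C)(C(C)C)C(C)C
F9 | step 4 | O-triisopropylsilyl-5-(dibromoacetyl)capsaicin (formed as its lithium enolate) | COc1cc(CNC(=O)CCCC/C=C/C(C)C)cc(C(=O)C(Br)Br)c1O[Si](C(C)C)(C(C)C)C(C)C
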